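**Plan**

1. Numbering: ring O1–O2–C3(CH3)(CH2CO2H)–C4H2–C5(CH3)(chain); chain C1′–C16′. The retrosynthesis first cuts the C9′=C10′ alkene (Julia–Kocienski olefination, sulfone on the ring fragment) and masks the acid as a methyl ester.
2. The 1,2-dioxolane is then cut at C3–C4 and O1–C5, a formal (3+2) disconnection into a silylperoxycarbenium ion (O1–O2–C3) and a 2-methyl-1-alkene (C4=C5).
3. Enabling feature: in the ring O1–O2–C3–C4–C5, C3 (bound to O2, CH3 and CH2CO2R) is at ketone oxidation level and can be a peroxycarbenium carbon. C5 is a fully substituted carbon on O1 and can arise as a tertiary cation from a 1,1-disubstituted alkene whose CH2 becomes C4.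
4. Forward order: peroxyketal (ozonolysis in MeOH, O-silylation) and bromoalkene (Cu-catalysed sp3–sp3 coupling) are made separately; the annulation builds the ring and both quaternary centres at once; then Br → tetrazolyl sulfone → triene; ester hydrolysis last. The triene comes after the cationic step because it would itself be attacked by the peroxycarbenium ion.
5. Stereochemistry: C3 and C5 (3R,5R, methyl groups cis) come from a chiral counter-anion in the annulation, which is enantioconvergent with respect to the racemic peroxyketal; 11E,13E come from the dienal; 9E from the olefination.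

Key step: step 4

Assumption: the sense of induction of the chiral anion cannot be predicted, so the catalyst antipode that gives the (3R,5R) series is chosen after a test reaction. The IDPi acid is a catalyst made separately from (R)- or (S)-BINOL and is not counted as a starting material.

**Route**

Step 1
Reactants: 1 methyl 3-methylbut-3-enoate
Product: 4 methyl 3-hydroperoxy-3-methoxybutanoate (racemic), via primary ozonide 2 (not isolated), via carbonyl oxide 3 (not isolated)
Conditions: O3, CH2Cl2/MeOH 4:1, −78 °C; N2 purge; concentrate below 20 °C, use crude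
Reagents that add atoms: ozone, [O-][O+]=O; methanol, CO
Why: Criegee ozonolysis in which the primary ozonide 2 should cleave to put the carbonyl oxide on the more substituted carbon (3, with loss of formaldehyde) and methanol traps 3 as the α-methoxy hydroperoxide; the new centre is racemic, which does not matter because it is planarised in step 4.

Step 2
Reactants: 4 methyl 3-hydroperoxy-3-methoxybutanoate
Product: 5 methyl 3-methoxy-3-[(triethylsilyl)peroxy]butanoate (racemic)
Conditions: Et3SiCl, imidazole, DMF, 0 °C
Reagents that add atoms: chlorotriethylsilane, CC[Si](Cl)(CC)CC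
Why: Standard O-silylation of an acidic hydroperoxide with a silyl chloride and imidazole; the Et3Si group later serves as the electrofuge that allows the peroxide oxygen to close the ring.

Step 3
Reactants: 6 (2-methylallyl)magnesium chloride; 7 1,8-dibromooctane (3 equiv)
Product: 8 11-bromo-2-methylundec-1-ene
Conditions: Li2CuCl4 (3 mol %), THF, −10 °C to rt, slow addition of 6; excess 7 removed by distillation
Reagents that add atoms: none
Why: Kochi-type copper-catalysed Grignard–alkyl bromide coupling; the two termini of the methallyl unit are equivalent, so SN2 and SN2′ delivery give the same product, and the excess of 7 should suppress double coupling.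

Step 4
Reactants: 5 methyl 3-methoxy-3-[(triethylsilyl)peroxy]butanoate; 8 11-bromo-2-methylundec-1-ene (1.5 equiv)
Product: 11 methyl 2-[(3R,5R)-5-(9-bromononyl)-3,5-dimethyl-1,2-dioxolan-3-yl]acetate, via silylperoxycarbenium ion 9 (not isolated), via tertiary carbocation 10 (not isolated)
Conditions: BINOL-derived imidodiphosphorimidate Brønsted acid (IDPi, HX*, 5 mol %), CH2Cl2, −78 to −60 °C; Et3N quench; silica chromatography
Reagents that add atoms: none
Why: Proposed new method: the confined IDPi acid, present after the first turnover as Et3Si–X*, should abstract methoxide from either enantiomer of racemic 5, so that both converge on the planar ion 9 held as a contact ion pair with the chiral anion; the CH2 terminus of alkene 8 then adds to C3 of 9 (new C3–C4 bond) to give cation 10, whose Et3Si-bearing peroxide oxygen closes onto C5 and returns Et3Si+ to the anion. The closest known reaction types are the SnCl4-promoted annulation of silyl peroxyketals with alkenes (racemic) and IDPi/silylium counter-anion-directed additions to oxocarbenium ions generated from acetals. The dioxolane is closed as a stepwise formal (3+2) annulation (O1–O2–C3 plus C4=C5): intermolecular C–C bond formation, then five-membered O–C closure onto a carbocation in which both former alkene carbons become ring atoms (formally 5-endo with respect to the alkene). C3 should be set by the anion shielding one face of 9 during C–C bond formation, and C5 by closure of 10 before it leaves the same chiral pocket, the cis-dimethyl (3R,5R) isomer being the one required. The substrate secures chemo- and regioselectivity (one nucleophilic π bond only, 1,1-disubstitution directs attack through CH2 to a tertiary cation, the primary bromide is inert, the triene is not yet present), but it does not bias the faces at C3 or C5 (CH3 against CH2 at both), so face selectivity must come from the catalyst and any trans isomer is removed by chromatography.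

Step 5
Reactants: 11 methyl 2-[(3R,5R)-5-(9-bromononyl)-3,5-dimethyl-1,2-dioxolan-3-yl]acetate
Product: 12 methyl 2-[(3R,5R)-3,5-dimethyl-5-{9-[(1-phenyl-1H-tetrazol-5-yl)sulfanyl]nonyl}-1,2-dioxolan-3-yl]acetate
Conditions: 1-phenyl-1H-tetrazole-5-thiol, K2CO3, DMF, rt
Reagents that add atoms: 1-phenyl-1H-tetrazole-5-thiol, Sc1nnnn1-c1ccccc1
Why: SN2 displacement of the primary bromide by a soft thiolate; the di-tertiary dialkyl peroxide should be inert to the thiolate and carbonate is too weak to enolise the ester.

Step 6
Reactants: 12 methyl 2-[(3R,5R)-3,5-dimethyl-5-{9-[(1-phenyl-1H-tetrazol-5-yl)sulfanyl]nonyl}-1,2-dioxolan-3-yl]acetate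
Product: 13 methyl 2-[(3R,5R)-3,5-dimethyl-5-{9-[(1-phenyl-1H-tetrazol-5-yl)sulfonyl]nonyl}-1,2-dioxolan-3-yl]acetate
Conditions: 30% aq. H2O2, (NH4)6Mo7O24·4H2O (10 mol %), EtOH, 0 °C to rt
Reagents that add atoms: hydrogen peroxide, OO
Why: Molybdate-catalysed oxidation of a sulfide to the sulfone; the medium is oxidising, so the ring peroxide is not at risk, and no alkene is present yet.

Step 7
Reactants: 13 methyl 2-[(3R,5R)-3,5-dimethyl-5-{9-[(1-phenyl-1H-tetrazol-5-yl)sulfonyl]nonyl}-1,2-dioxolan-3-yl]acetate; 14 (2E,4E)-hepta-2,4-dienal (isomerically pure, 1.5 equiv)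
Product: 18 methyl 2-[(3R,5R)-5-[(9E,11E,13E)-hexadeca-9,11,13-trien-1-yl]-3,5-dimethyl-1,2-dioxolan-3-yl]acetate, via potassium α-sulfonyl carbanion 15 (not isolated), via β-alkoxy sulfone adduct 16 (not isolated), via Smiles-rearranged sulfinate 17 (not isolated)
Conditions: KHMDS (1.05 equiv), DME, −60 °C, 20 min; then 14, −60 °C to rt, dark
Reagents that add atoms: none
Why: Julia–Kocienski olefination (addition, Smiles rearrangement, loss of SO2 and tetrazololate), expected to be E-selective because potassium tetrazolyl-sulfone anions add anti and adducts of conjugated aldehydes can eliminate through an allylically stabilised pathway; the sulfone α-H is far more acidic than the ester α-H, so one equivalent of base should leave the β-peroxy ester and the ring stereocentres untouched.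

Step 8
Reactants: 18 methyl 2-[(3R,5R)-5-[(9E,11E,13E)-hexadeca-9,11,13-trien-1-yl]-3,5-dimethyl-1,2-dioxolan-3-yl]acetate
Product: 20 2-[(3R,5R)-5-[(9E,11E,13E)-hexadeca-9,11,13-trien-1-yl]-3,5-dimethyl-1,2-dioxolan-3-yl]acetic acid, via lithium carboxylate 19 (not isolated)
Conditions: LiOH·H2O, THF/H2O 3:1, 0 °C to rt, dark; then 0.5 M HCl to pH 3–4 at 0 °C
Reagents that add atoms: lithium hydroxide, [Li+].[OH-]
Why: Saponification of an unhindered methyl ester at or below room temperature, a reaction type with precedent on 1,2-dioxolane-3-acetates; the fully substituted dioxolane and the triene should tolerate cold dilute hydroxide and brief mild acidification.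

**Compound list**

1 | methyl 3-methylbut-3-enoate | C=C(C)CC(=O)OC | starting material
2 | methyl 2-(4-methyl-1,2,3-trioxolan-4-yl)acetate (primary ozonide) | COC(=O)CC1(C)COOO1 | intermediate
3 | carbonyl oxide of methyl 3-oxobutanoate | COC(=O)CC(C)=[O+][O-] | intermediate
4 | methyl 3-hydroperoxy-3-methoxybutanoate (racemic) | COC(=O)CC(C)(OC)OO | intermediate
5 | methyl 3-methoxy-3-[(triethylsilyl)peroxy]butanoate (racemic) | COC(=O)CC(C)(OC)OO[Si](CC)(CC)CC | intermediate
6 | (2-methylallyl)magnesium chloride | C=C(C)C[Mg]Cl | starting material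
7 | 1,8-dibromooctane | BrCCCCCCCCBr | starting material
8 | 11-bromo-2-methylundec-1-ene | C=C(C)CCCCCCCCCBr | intermediate
9 | silylperoxycarbenium ion CH3C(=O+–OSiEt3)CH2CO2CH3 (ion pair with the IDPi anion) | COC(=O)CC(C)=[O+]O[Si](CC)(CC)CC | intermediate
10 | (3R)-configured tertiary carbocation formed by C3–C4 bond formation (ion pair with the IDPi anion) | COC(=O)C[C@@](C)(C[C+](C)CCCCCCCCCBr)OO[Si](CC)(CC)CC | intermediate
11 | methyl 2-[(3R,5R)-5-(9-bromononyl)-3,5-dimethyl-1,2-dioxolan-3-yl]acetate | BrCCCCCCCCC[C@]1(C)C[C@](C)(CC(=O)OC)OO1 | intermediate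
12 | methyl 2-[(3R,5R)-3,5-dimethyl-5-{9-[(1-phenyl-1H-tetrazol-5-yl)sulfanyl]nonyl}-1,2-dioxolan-3-yl]acetate | c1ccccc1-n1nnnc1SCCCCCCCCC[C@]1(C)C[C@](C)(CC(=O)OC)OO1 | intermediate
13 | methyl 2-[(3R,5R)-3,5-dimethyl-5-{9-[(1-phenyl-1H-tetrazol-5-yl)sulfonyl]nonyl}-1,2-dioxolan-3-yl]acetate | c1ccccc1-n1nnnc1S(=O)(=O)CCCCCCCCC[C@]1(C)C[C@](C)(CC(=O)OC)OO1 | intermediate
14 | (2E,4E)-hepta-2,4-dienal | CC/C=C/C=C/C=O | starting material
15 | potassium α-sulfonyl carbanion of 13 | [K+].c1ccccc1-n1nnnc1S(=O)(=O)[CH-]CCCCCCCC[C@]1(C)C[C@](C)(CC(=O)OC)OO1 | intermediate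
16 | β-alkoxy sulfone adduct of 15 and 14 (potassium alkoxide, diastereomer mixture at the two new carbons) | [K+].CC/C=C/C=C/C([O-])C(CCCCCCCC[C@]1(C)C[C@](C)(CC(=O)OC)OO1)S(=O)(=O)c1nnnn1-c1ccccc1 | intermediate
17 | potassium sulfinate after Smiles transfer of the tetrazolyl group from S to O | [K+].CC/C=C/C=C/C(Oc1nnnn1-c1ccccc1)C(CCCCCCCC[C@]1(C)C[C@](C)(CC(=O)OC)OO1)S(=O)[O-] | intermediate
18 | methyl 2-[(3R,5R)-5-[(9E,11E,13E)-hexadeca-9,11,13-trien-1-yl]-3,5-dimethyl-1,2-dioxolan-3-yl]acetate | CC/C=C/C=C/C=C/CCCCCCCC[C@]1(C)C[C@](C)(CC(=O)OC)OO1 | intermediate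
19 | lithium 2-[(3R,5R)-5-[(9E,11E,13E)-hexadeca-9,11,13-trien-1-yl]-3,5-dimethyl-1,2-dioxolan-3-yl]acetate | [Li+].CC/C=C/C=C/C=C/CCCCCCCC[C@]1(C)C[C@](C)(CC(=O)[O-])OO1 | intermediate
20 | 2-[(3R,5R)-5-[(9E,11E,13E)-hexadeca-9,11,13-trien-1-yl]-3,5-dimethyl-1,2-dioxolan-3-yl]acetic acid | CC/C=C/C=C/C=C/CCCCCCCC[C@]1(C)C[C@](C)(CC(=O)O)OO1 | target

**Count**

Total steps: 8. Longest linear sequence: 7 (steps 1, 2, 4, 5, 6, 7, 8); step 3 is the side branch.

**Steps most likely to fail**

Step 4 (proposed new method). The risks are insufficient face discrimination in the ion pair at C3 or C5, slow ionisation or catalyst inhibition at low temperature, and proton loss from the tertiary cation instead of ring closure. The fallback sets out from 5 and 8 and uses the established racemic annulation of this substrate class (SnCl4, 1 equiv, CH2Cl2, −78 °C). After removal of the trans isomer on silica this should give racemic methyl 2-[(3R*,5R*)-5-(9-bromononyl)-3,5-dimethyl-1,2-dioxolan-3-yl]acetate F1. F1 is then resolved by preparative HPLC on a polysaccharide chiral stationary phase, and the (3R,5R) enantiomer re-enters the route at 11.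

Step 7. The risks are incomplete E selectivity at the new C9′=C10′ bond, deprotonation α to the ester with E1cB opening of the dioxolane (and re-closure with loss of configuration at C3), and self-condensation of the sulfone anion. The fallback sets out from 11 and reverses the roles of the partners in a Horner–Wadsworth–Emmons olefination. Ganem oxidation of the bromide (Me3NO, DMSO, rt) should give methyl 2-[(3R,5R)-3,5-dimethyl-5-(9-oxononyl)-1,2-dioxolan-3-yl]acetate F2. The phosphonate is made from 14: Luche reduction (NaBH4, CeCl3·7H2O, MeOH, 0 °C) to (2E,4E)-hepta-2,4-dien-1-ol F3, PBr3 (Et2O, 0 °C) to (2E,4E)-1-bromohepta-2,4-diene F4, and Arbuzov reaction with triethyl phosphite (100 °C) to diethyl [(2E,4E)-hepta-2,4-dien-1-yl]phosphonate F5. The lithium anion of F5 (LiHMDS, THF, −78 °C) is formed first and then treated with F2 (−78 to 0 °C), so the amide base never meets the dioxolane ester; the sequence returns to the route at 18.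

Step 8. The risks are hydroxide-induced enolisation of the β-peroxy ester with retro-oxa-Michael opening of the ring, epimerisation at C3 on re-closure, and degradation of the triene acid during acidification. The fallback sets out from 18 and replaces chemical saponification by biocatalytic hydrolysis (pig liver esterase or an immobilised lipase, pH 7 phosphate buffer with acetone as co-solvent, rt). This proceeds through an acyl-enzyme without free hydroxide or an acidification step, and comes back to the route at 20.

**Further compounds**

F1 | step 4 | racemic methyl 2-[(3R*,5R*)-5-(9-bromononyl)-3,5-dimethyl-1,2-dioxolan-3-yl]acetate (both enantiomers shown) | BrCCCCCCCCC[C@]1(C)C[C@](C)(CC(=O)OC)OO1.BrCCCCCCCCC[C@@]1(C)C[C@@](C)(CC(=O)OC)OO1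
F2 | step 7 | methyl 2-[(3R,5R)-3,5-dimethyl-5-(9-oxononyl)-1,2-dioxolan-3-yl]acetate | O=CCCCCCCCC[C@]1(C)C[C@](C)(CC(=O)OC)OO1
F3 | step 7 | (2E,4E)-hepta-2,4-dien-1-ol | CC/C=C/C=C/CO
F4 | step 7 | (2E,4E)-1-bromohepta-2,4-diene | CC/C=C/C=C/CBr
F5 | step 7 | diethyl [(2E,4E)-hepta-2,4-dien-1-yl]phosphonate | CC/C=C/C=C/CP(=O)(OCC)OCC
F0 | step 8 | none | none
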